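**Strategy.** The route rests on disconnecting the bond shared by the fulvene five-membered ring and the seven-membered ketone ring, between the fulvene carbon that carries the ring C=O and the one bonded to the quaternary C–CH3 carbon. A rhodium-catalysed allenic Pauson–Khand reaction forms this bond, the cycloheptene and the cyclopentenone in one operation; its CO becomes the ester-bearing fulvene carbon and its acyloxyallene carbon the ring ketone. The precursor is a fully stereodefined indolizidine carrying, cis on the pyrrolidine, a silylalkyne and a propargylic acetate chain. A final C-acylation of the cyclopentadienide closes the second seven-membered ring.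

Key step: step 17

Remark: aldehydes 5 and 25 are taken as commercial; stereocentres left open in the SMILES of 7, 9, 18, 19 and 26–29 are mixtures that are erased or corrected later; 32–34 are drawn as single tautomers.

Step 1
Reactants: 1 methyl 3-oxopentanoate
Product: 2 methyl 2-(2-ethyl-1,3-dioxolan-2-yl)acetate
Conditions: HOCH2CH2OH, TsOH (cat.), toluene, reflux (Dean–Stark)
Reagents that add atoms: ethylene glycol OCCO
Why: Acid-catalysed ketalisation with azeotropic removal of water masks the future ring ketone; no stereocentre is formed.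

Step 2
Reactants: 2 methyl 2-(2-ethyl-1,3-dioxolan-2-yl)acetate; 3 methyl acetate
Product: 4 methyl 4-(2-ethyl-1,3-dioxolan-2-yl)-3-oxobutanoate
Conditions: LiN(iPr)2 (3 equiv), 3 (3 equiv), THF, −78 °C; then 2, −78 → −30 °C; aq. NH4Cl
Reagents that add atoms: none
Why: Crossed Claisen condensation of the lithium enolate of 3 with ester 2 should give the β-keto ester, deprotonation of the product driving the equilibrium.

Step 3
Reactants: 5 4-[(tert-butyldimethylsilyl)oxy]butanal; 6 nitromethane
Product: 8 (E)-nitroalkene, via nitro alcohol 7 (not isolated)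
Conditions: 6 (5 equiv), KOtBu (10 mol %), THF/tBuOH, 0 °C; then MsCl, Et3N, CH2Cl2, 0 °C
Reagents that add atoms: none
Why: Henry (nitroaldol) reaction followed by mesylation–elimination should give the thermodynamically favoured E-nitroalkene.

Step 4
Reactants: 4 β-keto ester; 8 (E)-nitroalkene
Product: 9 (3S)-γ-nitro β-keto ester (C2 epimers)
Conditions: 1-[3,5-bis(trifluoromethyl)phenyl]-3-[(1R,2R)-2-(dimethylamino)cyclohexyl]thiourea (10 mol %), toluene, rt
Reagents that add atoms: none
Why: Bifunctional thiourea-catalysed asymmetric Michael addition; the catalyst binds the nitro group and delivers the enol to one face, setting the S centre that carries the side chain (the (R,R)-catalyst is chosen because its enantiomer gives (S)-adducts of β-nitrostyrene and an alkyl group inverts the CIP ranking), while the β-keto ester carbon remains an epimer mixture that is erased in steps 5–7.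

Step 5
Reactants: 9 γ-nitro β-keto ester
Product: 10 cyclic enamino ester
Conditions: H2 (1 atm), Raney Ni, MeOH, rt
Reagents that add atoms: none
Why: Nitro reduction releases the amine, which condenses with the ketone to the five-membered vinylogous carbamate, a thermodynamic sink that should prevent lactam formation with the ester.

Step 6
Reactants: 10 cyclic enamino ester
Product: 12 all-cis N-Boc pyrrolidine ester, via free pyrrolidine 11 (not isolated)
Conditions: H2 (5 atm), PtO2, MeOH/AcOH (9:1), rt; filter; then Boc2O, Et3N, CH2Cl2, rt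
Reagents that add atoms: di-tert-butyl dicarbonate CC(C)(C)OC(=O)OC(=O)OC(C)(C)C
Why: Heterogeneous hydrogenation of the tetrasubstituted enamine C=C should add both hydrogens to the face opposite the C4 side chain, giving the all-cis 2,3,4-trisubstituted pyrrolidine, and carbamate formation removes the N–H before enolate chemistry.

Step 7
Reactants: 12 all-cis N-Boc pyrrolidine ester
Product: 13 3-methylated ester
Conditions: LiN(iPr)2, THF, −78 °C; MeI, −78 → −40 °C
Reagents that add atoms: iodomethane CI
Why: Ester enolate alkylation; the C2 and C4 arms are cis on one face of the planar enolate, so iodomethane should attack from the opposite face, placing the methyl trans to both and leaving the ester carbon on their face (sets the quaternary centre).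

Step 8
Reactants: 13 3-methylated ester
Product: 14 neopentyl aldehyde
Conditions: iBu2AlH (1.2 equiv), CH2Cl2, −78 °C; aq. KNaC4H4O6
Reagents that add atoms: none
Why: Partial hydride reduction of the hindered α-quaternary ester should stop at the tetrahedral aluminium hemiacetal, which releases the non-enolisable aldehyde on work-up.

Step 9
Reactants: 14 neopentyl aldehyde
Product: 15 terminal alkyne
Conditions: dimethyl (1-diazo-2-oxopropyl)phosphonate, K2CO3, MeOH, 0 °C → rt
Reagents that add atoms: dimethyl (1-diazo-2-oxopropyl)phosphonate CC(=O)C(=[N+]=[N-])P(=O)(OC)OC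
Why: Seyferth–Gilbert homologation (Ohira–Bestmann variant) converts the aldehyde into the terminal alkyne with one added carbon; the quaternary centre cannot epimerise.

Step 10
Reactants: 15 terminal alkyne
Product: 17 indolizidin-7-one, via amino ketone 16 (not isolated)
Conditions: 3 M HCl (aq), THF, 50 °C; then 37 % aq. CH2O (1.1 equiv), NaOAc (pH 4), EtOH, 60 °C; NaOH work-up
Reagents that add atoms: formaldehyde C=O
Why: Acid removes the carbamate, the dioxolane and the silyl ether, and the liberated β-amino ethyl ketone should undergo an intramolecular Mannich reaction with the formaldehyde-derived iminium ion (6-endo-trig through the enol of the ethyl side) to the 4-piperidone ring, whose α-methyl centre equilibrates to the equatorial position (trans to the ring-fusion C–C bond).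

Step 11
Reactants: 17 indolizidin-7-one
Product: 18 nitrile (C7 epimers)
Conditions: TosMIC, KOtBu, DME/EtOH, 0 → 40 °C
Reagents that add atoms: p-toluenesulfonylmethyl isocyanide Cc1ccc(cc1)S(=O)(=O)C[N+]#[C-]
Why: van Leusen reductive cyanation converts the ketone into the nitrile with one added carbon; the new centre forms as a mixture that is corrected in step 12.

Step 12
Reactants: 18 nitrile
Product: 20 trans methyl ester, via epimeric ester mixture 19 (not isolated)
Conditions: HCl (g), MeOH, 0 °C → rt; H2O (2 equiv); evaporate; then NaOMe, MeOH, 50 °C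
Reagents that add atoms: methanol CO; water O
Why: Pinner reaction turns the nitrile into the methyl ester, and methoxide then epimerises the α-centre under thermodynamic control to the all-equatorial isomer (ester trans to the neighbouring methyl, cis to the ring-fusion C–C bond).

Step 13
Reactants: 20 trans methyl ester
Product: 22 C-silylated alkyne, via bis-silylated compound 21 (not isolated)
Conditions: Zn(OTf)2 (20 mol %), Et3N, Me3SiOTf, CH2Cl2, rt; then citric acid, MeOH/H2O
Reagents that add atoms: trimethylsilyl trifluoromethanesulfonate C[Si](C)(C)OS(=O)(=O)C(F)(F)F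
Why: Zinc-acetylide-mediated C-silylation of the terminal alkyne distinguishes it from the alkyne made in step 15, and the transient O-silyl ether is cleaved on mild acidic work-up.

Step 14
Reactants: 22 C-silylated alkyne
Product: 23 side-chain aldehyde
Conditions: Dess–Martin periodinane, NaHCO3, CH2Cl2, 0 °C → rt
Reagents that add atoms: none
Why: Dess–Martin oxidation of the primary alcohol should tolerate the tertiary amine, the ester and the silylalkyne.

Step 15
Reactants: 23 side-chain aldehyde
Product: 24 side-chain terminal alkyne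
Conditions: Me3SiCHN2, LiN(iPr)2, THF, −78 → 0 °C
Reagents that add atoms: (trimethylsilyl)diazomethane C[Si](C)(C)C=[N+]=[N-]
Why: Colvin rearrangement with lithiated (trimethylsilyl)diazomethane homologates the aldehyde to the alkyne without the basic methanol that would cleave the C-silyl group.

Step 16
Reactants: 24 side-chain terminal alkyne; 25 3-[(tert-butyldimethylsilyl)oxy]propanal
Product: 27 propargylic acetate, via propargylic alcohol 26 (not isolated)
Conditions: LiN(SiMe3)2, THF, −78 °C; 25; then Ac2O, −78 → 0 °C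
Reagents that add atoms: acetic anhydride CC(=O)OC(C)=O
Why: Addition of the lithium acetylide to the aldehyde and in situ O-acetylation of the alkoxide; the carbinol centre forms as a mixture that is destroyed in steps 17–18.

Step 17
Reactants: 27 propargylic acetate
Product: 29 tetracyclic alkylidenecyclopentenone, via allenyl acetate 28 (not isolated)
Conditions: [Rh(CO)2Cl]2 (10 mol %), CO (1 atm), CF3CO2H (1.0 equiv), ClCH2CH2Cl, 80 °C; NaHCO3 work-up
Reagents that add atoms: carbon monoxide [C-]#[O+]
Why: The rhodium catalyst should first effect a 1,3-acyloxy shift (formal [3,3]) of the propargylic acetate to the 1-acetoxyallene 28 and then undergo oxidative cyclisation with the silylalkyne and the distal allene π bond, which forms the C–C bond between the internal alkyne carbon (on the quaternary C1) and the central allene carbon; CO insertion and reductive elimination deliver the 4-alkylidenecyclopent-2-enone. The closest known reactions are the rhodium-catalysed allenic Pauson–Khand cyclocarbonylations of allenyl carboxylates and of 3-sulfonyl-1,2-dien-8-ynes to bicyclo[5.3.0]decadienones, and the rhodium-catalysed 1,3-acyloxy migration/carbonylation cascades of propargyl esters. The cycloheptene is closed by the alkyne–allene coupling within the rhodacycle (the enol acetate C=C ends up endocyclic), and the cyclopentenone by the [2+2+1] assembly of alkyne, distal allene π bond and CO. The only new stereocentre, the ring CH bearing the silyloxyethyl arm, is uncontrolled and is erased by enolisation in step 18, so both allene epimers converge. The step needs distal- over proximal-π-bond selectivity and CO insertion rather than β-hydride elimination: the former is secured by monovalent rhodium (as opposed to Mo(CO)6) and by the fully substituted acetoxy-bearing proximal carbon, the latter by the CO atmosphere, while the cis 1,2-relationship of the two arms on the pyrrolidine pre-organises the tether. The basic nitrogen is masked as its trifluoroacetate so that it cannot bind the catalyst.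

Step 18
Reactants: 29 tetracyclic alkylidenecyclopentenone
Product: 30 fulvenyl triflate
Conditions: KN(SiMe3)2, THF, −78 °C; PhNTf2
Reagents that add atoms: N-phenylbis(trifluoromethanesulfonimide) O=S(=O)(N(c1ccccc1)S(=O)(=O)C(F)(F)F)C(F)(F)F
Why: Deprotonation of the doubly activated ring C–H next to the ketone gives a cross-conjugated fulvenolate that is O-triflated (enol triflate formation), which removes the uncontrolled centre.

Step 19
Reactants: 30 fulvenyl triflate
Product: 31 fulvene methyl ester
Conditions: Pd(OAc)2 (10 mol %), dppp, CO (1 atm), MeOH, Et3N, DMF, 50 °C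
Reagents that add atoms: carbon monoxide [C-]#[O+]; methanol CO
Why: Palladium-catalysed methoxycarbonylation of the vinyl triflate (oxidative addition, CO insertion, methanolysis) should install the ring ester on the carbon that came from CO in step 17.

Step 20
Reactants: 31 fulvene methyl ester
Product: 32 cyclopentadiene carboxylic acid
Conditions: LiOH, THF/MeOH/H2O, 40 °C; aq. HCl to pH 6
Reagents that add atoms: lithium hydroxide [Li+].[OH-]
Why: Hydroxide should cleave the enol acetate to the acyl cyclopentadienide (whose ring C–Si bond is protodesilylated) and saponify the aliphatic ester, while the ring ester is protected as part of the delocalised anion.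

Step 21
Reactants: 32 cyclopentadiene carboxylic acid
Product: 34 target, via silyl ether 33 (not isolated)
Conditions: EDC·HCl, DMAP, CH2Cl2 (2 mM), rt; then HF·pyridine, THF, 0 °C → rt
Reagents that add atoms: none
Why: Carbodiimide/DMAP C-acylation of a strongly acidic carbon acid (as for Meldrum's acid or tetramic acids) should occur at the only unsubstituted ring carbon and close the second seven-membered ring as the chelated hydroxyfulvene; the bridge can form only cis across the piperidine, which fixes the α-centre, and fluoride then removes the silyl ether.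

**Compound list**

1 | methyl 3-oxopentanoate | CCC(=O)CC(=O)OC | starting material
2 | methyl 2-(2-ethyl-1,3-dioxolan-2-yl)acetate | CCC1(CC(=O)OC)OCCO1 | intermediate
3 | methyl acetate | CC(=O)OC | starting material
4 | methyl 4-(2-ethyl-1,3-dioxolan-2-yl)-3-oxobutanoate | CCC1(CC(=O)CC(=O)OC)OCCO1 | intermediate
5 | 4-[(tert-butyldimethylsilyl)oxy]butanal | O=CCCCO[Si](C)(C)C(C)(C)C | starting material
6 | nitromethane | C[N+](=O)[O-] | starting material
7 | 5-[(tert-butyldimethylsilyl)oxy]-1-nitropentan-2-ol (racemic) | [O-][N+](=O)CC(O)CCCO[Si](C)(C)C(C)(C)C | intermediate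
8 | (E)-tert-butyldimethyl[(5-nitropent-4-en-1-yl)oxy]silane | [O-][N+](=O)/C=C/CCCO[Si](C)(C)C(C)(C)C | intermediate
9 | methyl (3S)-6-[(tert-butyldimethylsilyl)oxy]-2-[2-(2-ethyl-1,3-dioxolan-2-yl)acetyl]-3-(nitromethyl)hexanoate (C2 epimers) | [O-][N+](=O)C[C@@H](CCCO[Si](C)(C)C(C)(C)C)C(C(=O)OC)C(=O)CC1(CC)OCCO1 | intermediate
10 | methyl (4S)-4-{3-[(tert-butyldimethylsilyl)oxy]propyl}-2-[(2-ethyl-1,3-dioxolan-2-yl)methyl]-4,5-dihydro-1H-pyrrole-3-carboxylate | COC(=O)C1=C(CC2(CC)OCCO2)NC[C@H]1CCCO[Si](C)(C)C(C)(C)C | intermediate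
11 | methyl (2R,3R,4S)-4-{3-[(tert-butyldimethylsilyl)oxy]propyl}-2-[(2-ethyl-1,3-dioxolan-2-yl)methyl]pyrrolidine-3-carboxylate (all-cis) | N1C[C@@H](CCCO[Si](C)(C)C(C)(C)C)[C@@H](C(=O)OC)[C@H]1CC2(CC)OCCO2 | intermediate
12 | 1-tert-butyl 3-methyl (2R,3R,4S)-4-{3-[(tert-butyldimethylsilyl)oxy]propyl}-2-[(2-ethyl-1,3-dioxolan-2-yl)methyl]pyrrolidine-1,3-dicarboxylate | CC(C)(C)OC(=O)N1C[C@@H](CCCO[Si](C)(C)C(C)(C)C)[C@@H](C(=O)OC)[C@H]1CC2(CC)OCCO2 | intermediate
13 | 1-tert-butyl 3-methyl (2R,3R,4S)-4-{3-[(tert-butyldimethylsilyl)oxy]propyl}-2-[(2-ethyl-1,3-dioxolan-2-yl)methyl]-3-methylpyrrolidine-1,3-dicarboxylate | CC(C)(C)OC(=O)N1C[C@@H](CCCO[Si](C)(C)C(C)(C)C)[C@@](C)(C(=O)OC)[C@H]1CC2(CC)OCCO2 | intermediate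
14 | tert-butyl (2R,3R,4S)-4-{3-[(tert-butyldimethylsilyl)oxy]propyl}-2-[(2-ethyl-1,3-dioxolan-2-yl)methyl]-3-formyl-3-methylpyrrolidine-1-carboxylate | CC(C)(C)OC(=O)N1C[C@@H](CCCO[Si](C)(C)C(C)(C)C)[C@@](C)(C=O)[C@H]1CC2(CC)OCCO2 | intermediate
15 | tert-butyl (2R,3S,4S)-4-{3-[(tert-butyldimethylsilyl)oxy]propyl}-2-[(2-ethyl-1,3-dioxolan-2-yl)methyl]-3-ethynyl-3-methylpyrrolidine-1-carboxylate | CC(C)(C)OC(=O)N1C[C@@H](CCCO[Si](C)(C)C(C)(C)C)[C@@](C)(C#C)[C@H]1CC2(CC)OCCO2 | intermediate
16 | 1-[(2R,3S,4S)-3-ethynyl-4-(3-hydroxypropyl)-3-methylpyrrolidin-2-yl]butan-2-one | N1C[C@@H](CCCO)[C@@](C)(C#C)[C@H]1CC(=O)CC | intermediate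
17 | (1S,2S,6R,8aR)-1-ethynyl-2-(3-hydroxypropyl)-1,6-dimethylhexahydroindolizin-7(1H)-one | C[C@@H]1CN2C[C@@H](CCCO)[C@@](C)(C#C)[C@H]2CC1=O | intermediate
18 | (1S,2S,6S,8aR)-1-ethynyl-2-(3-hydroxypropyl)-1,6-dimethyloctahydroindolizine-7-carbonitrile (C7 epimers) | C[C@@H]1CN2C[C@@H](CCCO)[C@@](C)(C#C)[C@H]2CC1C#N | intermediate
19 | methyl (1S,2S,6S,8aR)-1-ethynyl-2-(3-hydroxypropyl)-1,6-dimethyloctahydroindolizine-7-carboxylate (C7 epimers) | C[C@@H]1CN2C[C@@H](CCCO)[C@@](C)(C#C)[C@H]2CC1C(=O)OC | intermediate
20 | methyl (1S,2S,6S,7R,8aR)-1-ethynyl-2-(3-hydroxypropyl)-1,6-dimethyloctahydroindolizine-7-carboxylate | C[C@@H]1CN2C[C@@H](CCCO)[C@@](C)(C#C)[C@H]2C[C@H]1C(=O)OC | intermediate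
21 | methyl (1S,2S,6S,7R,8aR)-1,6-dimethyl-1-[(trimethylsilyl)ethynyl]-2-{3-[(trimethylsilyl)oxy]propyl}octahydroindolizine-7-carboxylate | C[C@@H]1CN2C[C@@H](CCCO[Si](C)(C)C)[C@@](C)(C#C[Si](C)(C)C)[C@H]2C[C@H]1C(=O)OC | intermediate
22 | methyl (1S,2S,6S,7R,8aR)-2-(3-hydroxypropyl)-1,6-dimethyl-1-[(trimethylsilyl)ethynyl]octahydroindolizine-7-carboxylate | C[C@@H]1CN2C[C@@H](CCCO)[C@@](C)(C#C[Si](C)(C)C)[C@H]2C[C@H]1C(=O)OC | intermediate
23 | methyl (1S,2S,6S,7R,8aR)-1,6-dimethyl-2-(3-oxopropyl)-1-[(trimethylsilyl)ethynyl]octahydroindolizine-7-carboxylate | C[C@@H]1CN2C[C@@H](CCC=O)[C@@](C)(C#C[Si](C)(C)C)[C@H]2C[C@H]1C(=O)OC | intermediate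
24 | methyl (1S,2S,6S,7R,8aR)-2-(but-3-yn-1-yl)-1,6-dimethyl-1-[(trimethylsilyl)ethynyl]octahydroindolizine-7-carboxylate | C[C@@H]1CN2C[C@@H](CCC#C)[C@@](C)(C#C[Si](C)(C)C)[C@H]2C[C@H]1C(=O)OC | intermediate
25 | 3-[(tert-butyldimethylsilyl)oxy]propanal | O=CCCO[Si](C)(C)C(C)(C)C | starting material
26 | methyl (1S,2S,6S,7R,8aR)-2-{7-[(tert-butyldimethylsilyl)oxy]-5-hydroxyhept-3-yn-1-yl}-1,6-dimethyl-1-[(trimethylsilyl)ethynyl]octahydroindolizine-7-carboxylate (carbinol epimers) | C[C@@H]1CN2C[C@@H](CCC#CC(O)CCO[Si](C)(C)C(C)(C)C)[C@@](C)(C#C[Si](C)(C)C)[C@H]2C[C@H]1C(=O)OC | intermediate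
27 | methyl (1S,2S,6S,7R,8aR)-2-{5-acetoxy-7-[(tert-butyldimethylsilyl)oxy]hept-3-yn-1-yl}-1,6-dimethyl-1-[(trimethylsilyl)ethynyl]octahydroindolizine-7-carboxylate (carbinol epimers) | C[C@@H]1CN2C[C@@H](CCC#CC(OC(C)=O)CCO[Si](C)(C)C(C)(C)C)[C@@](C)(C#C[Si](C)(C)C)[C@H]2C[C@H]1C(=O)OC | intermediate
28 | methyl (1S,2S,6S,7R,8aR)-2-{3-acetoxy-7-[(tert-butyldimethylsilyl)oxy]hepta-3,4-dien-1-yl}-1,6-dimethyl-1-[(trimethylsilyl)ethynyl]octahydroindolizine-7-carboxylate (allene epimers) | C[C@@H]1CN2C[C@@H](CCC(OC(C)=O)=C=CCCO[Si](C)(C)C(C)(C)C)[C@@](C)(C#C[Si](C)(C)C)[C@H]2C[C@H]1C(=O)OC | intermediate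
29 | cyclocarbonylation product: indolizidine of 27 fused at C1–C2 to a cycloheptene whose endocyclic enol acetate C=C is exocyclic to a cyclopent-2-enone; Me3Si on the enone α-carbon, 2-(TBS-oxy)ethyl on the sp3 ring CH (epimers), C7 methyl ester | C[C@@H]1CN2C[C@H]3CCC(OC(C)=O)=C4C(CCO[Si](C)(C)C(C)(C)C)C(=O)C([Si](C)(C)C)=C4[C@@]3(C)[C@H]2C[C@H]1C(=O)OC | intermediate
30 | fulvenyl triflate derived from 29 (ring ketone as enol triflate, exocyclic fulvene C=C is the enol acetate) | C[C@@H]1CN2C[C@H]3CCC(OC(C)=O)=C4C(CCO[Si](C)(C)C(C)(C)C)=C(OS(=O)(=O)C(F)(F)F)C([Si](C)(C)C)=C4[C@@]3(C)[C@H]2C[C@H]1C(=O)OC | intermediate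
31 | fulvene methyl ester (triflate of 30 replaced by CO2Me) | C[C@@H]1CN2C[C@H]3CCC(OC(C)=O)=C4C(CCO[Si](C)(C)C(C)(C)C)=C(C(=O)OC)C([Si](C)(C)C)=C4[C@@]3(C)[C@H]2C[C@H]1C(=O)OC | intermediate
32 | tetracyclic 7-carboxylic acid with the cycloheptenone-fused methyl cyclopentadienecarboxylate (ring CH2 tautomer; zwitterionic with the amine) | C[C@@H]1CN2C[C@H]3CCC(=O)C=4C(CCO[Si](C)(C)C(C)(C)C)=C(C(=O)OC)CC=4[C@@]3(C)[C@H]2C[C@H]1C(=O)O | intermediate
33 | O-(tert-butyldimethylsilyl) derivative of the target | COC(=O)C1=C(CCO[Si](C)(C)C(C)(C)C)C2=C3C1=C(O)[C@@H]1C[C@H]4N(C[C@@H](CCC2=O)[C@@]34C)C[C@H]1C | intermediate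
34 | target | COC(=O)C1=C(CCO)C2=C3C1=C(O)[C@@H]1C[C@H]4N(C[C@@H](CCC2=O)[C@@]34C)C[C@H]1C | target

**Step count.** Total: 21 steps. Longest linear sequence: 20 steps (steps 1, 2 and 4–21, from methyl 3-oxopentanoate).

**Steps most likely to fail**

Step 17. The 1,3-acyloxy shift may be outrun by 1,2-acyloxy migration or by ene-type cycloisomerisation (β-hydride elimination from the rhodacycle before CO insertion), so that the acetoxyallene never enters the carbonylative cycle. The fallback keeps the same ring-closing bond but carries a sulfonyl group on the allene and brings in the ring-ketone oxygen only after cyclisation. It sets out from propargylic alcohol 26, isolated by omitting the anhydride quench of step 16. PhSCl/Et3N at −78 °C → rt should give, by [2,3]-sigmatropic rearrangement of the sulfenate, the allenyl sulfoxide F1. Oxidation of its trifluoroacetate salt with mCPBA should give the allenyl sulfone F2. Cyclocarbonylation of this 3-sulfonyl-1,2-dien-8-yne with [Rh(CO)2Cl]2 under CO should give the vinyl sulfone cyclopentenone F3. The conditions of steps 18 and 19 should give the fulvenyl triflate F4 and the fulvene ester F5. Under the LiOH conditions of step 20, hydroxide should add to the sulfonyl-bearing exocyclic fulvene carbon and expel benzenesulfinate, which returns the route to 32.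

Step 21. The activated acid may be diverted to anhydride or N-acylurea oligomers, because the piperidine must flip to its triaxial chair before the acyl group can reach the ring carbon. The fallback sets out from 31 and skips 32. NaOMe in MeOH at 65 °C should cleave the enol acetate and the C–Si bond and then drive a Lacey–Dieckmann-type Claisen condensation of the cyclopentadienide onto the intact aliphatic methyl ester, with deprotonation of the tricarbonyl product as driving force. This gives 33 directly, and HF·pyridine then gives 34. The fallback makes no new compound (F0).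

Step 11. Retro-Michael opening and enolisation of the β-amino ketone under the strongly basic conditions may compete with addition of the hindered isocyanide anion to the α-branched ketone. The fallback sets out from 17. Wittig methoxymethylenation (Ph3PCH2OMe chloride, KN(SiMe3)2, excess) should give the enol ether F6. Aqueous HCl hydrolysis followed by DBU equilibration should give the equatorial aldehyde F7. Pinnick oxidation (NaClO2, NaH2PO4, 2-methyl-2-butene) should give the acid F8, and Me3SiCHN2 in MeOH returns the route to 20.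

**Further compounds**

F1 | step 17 | allenyl sulfoxide (3-(phenylsulfinyl)hepta-3,4-dienyl analogue of 28) | C[C@@H]1CN2C[C@@H](CCC(S(=O)c3ccccc3)=C=CCCO[Si](C)(C)C(C)(C)C)[C@@](C)(C#C[Si](C)(C)C)[C@H]2C[C@H]1C(=O)OC
F2 | step 17 | allenyl sulfone (3-(phenylsulfonyl)hepta-3,4-dienyl analogue of 28) | C[C@@H]1CN2C[C@@H](CCC(S(=O)(=O)c3ccccc3)=C=CCCO[Si](C)(C)C(C)(C)C)[C@@](C)(C#C[Si](C)(C)C)[C@H]2C[C@H]1C(=O)OC
F3 | step 17 | vinyl sulfone cyclopentenone (phenylsulfonyl analogue of 29) | C[C@@H]1CN2C[C@H]3CCC(S(=O)(=O)c5ccccc5)=C4C(CCO[Si](C)(C)C(C)(C)C)C(=O)C([Si](C)(C)C)=C4[C@@]3(C)[C@H]2C[C@H]1C(=O)OC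
F4 | step 17 | fulvenyl triflate (phenylsulfonyl analogue of 30) | C[C@@H]1CN2C[C@H]3CCC(S(=O)(=O)c5ccccc5)=C4C(CCO[Si](C)(C)C(C)(C)C)=C(OS(=O)(=O)C(F)(F)F)C([Si](C)(C)C)=C4[C@@]3(C)[C@H]2C[C@H]1C(=O)OC
F5 | step 17 | fulvene methyl ester (phenylsulfonyl analogue of 31) | C[C@@H]1CN2C[C@H]3CCC(S(=O)(=O)c5ccccc5)=C4C(CCO[Si](C)(C)C(C)(C)C)=C(C(=O)OC)C([Si](C)(C)C)=C4[C@@]3(C)[C@H]2C[C@H]1C(=O)OC
F0 | step 21 | none | none
F6 | step 11 | (1S,2S,6S,8aR)-1-ethynyl-2-(3-hydroxypropyl)-7-(methoxymethylidene)-1,6-dimethyloctahydroindolizine (E/Z mixture) | C[C@@H]1CN2C[C@@H](CCCO)[C@@](C)(C#C)[C@H]2CC1=COC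
F7 | step 11 | (1S,2S,6S,7R,8aR)-1-ethynyl-2-(3-hydroxypropyl)-1,6-dimethyloctahydroindolizine-7-carbaldehyde | C[C@@H]1CN2C[C@@H](CCCO)[C@@](C)(C#C)[C@H]2C[C@H]1C=O
F8 | step 11 | (1S,2S,6S,7R,8aR)-1-ethynyl-2-(3-hydroxypropyl)-1,6-dimethyloctahydroindolizine-7-carboxylic acid | C[C@@H]1CN2C[C@@H](CCCO)[C@@](C)(C#C)[C@H]2C[C@H]1C(=O)O
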